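**Plan**

- Retrosynthesis: the pyran ring of the 2H-chromene is cut at O1–C2 and at C4–C4a together, giving a mono-silylated hydroquinone and a C20 enal (7,8,11,12-tetrahydroretinal). The enal is then cut at the CH2–CH2 bond next to the cyclohexene into β-cyclogeranyl phenyl sulfone and 8-bromogeranyl acetate.
- Enabling feature: O1–C8a–C4a is a phenol oxygen with its ortho carbon, and C4–C3–C2(CH3) is the carbonyl carbon, α-carbon and methyl-bearing β-carbon of a 3-methyl-2-enal. The benzene ring is para-dioxygenated, so both ortho CH positions of the phenol are equivalent and para is blocked.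
- Forward: the cyclohexene ring (β-cyclocitral) and both alkenes (geranyl acetate) are bought. The chain is joined by sulfone-anion allylation and desulfonylation, then oxidised to the enal. The pyran ring is closed onto the arene in the second-to-last step, and desilylation ends the route.
- Stereochemistry: the only stereocentre, C2 (S), is made when the phenol oxygen closes on the tertiary allyl terminus inside a chiral ion pair. The side-chain 3E alkene is the 6E alkene of 8-hydroxygeranyl acetate, carried through unchanged.

Key step: step 8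

Assumption: the sense of induction of the chiral acid in step 8 cannot be predicted with confidence; the (R)-acid is written, and its (S)-antipode is used instead if a first run shows the (2R)-chromene.

**Route**

Step 1
Reactants: 1 β-cyclocitral (2,6,6-trimethylcyclohex-1-ene-1-carbaldehyde)
Product: 2 β-cyclogeraniol [(2,6,6-trimethylcyclohex-1-en-1-yl)methanol]
Conditions: NaBH4, MeOH, 0 °C
Reagents that add atoms: none
Why: Borohydride 1,2-reduction of the hindered aldehyde, in which conjugate reduction cannot compete because the β-carbon is fully substituted.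

Step 2
Reactants: 2 β-cyclogeraniol
Product: 4 β-cyclogeranyl phenyl sulfone, via β-cyclogeranyl bromide 3 (not isolated)
Conditions: PBr3, pyridine (cat.), Et2O, −10 °C; crude bromide, PhSO2Na, DMF, rt
Reagents that add atoms: sodium benzenesulfinate, [Na+].[O-]S(=O)c1ccccc1; phosphorus tribromide, BrP(Br)Br (its bromine stands in intermediate 3 only)
Why: PBr3 turns the primary allylic alcohol into the labile bromide 3, which is displaced at once by the sulfur of benzenesulfinate in an SN2 reaction (S-alkylation of a sulfinate) to give the sulfone.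

Step 3
Reactants: 5 geranyl acetate [(2E)-3,7-dimethylocta-2,6-dien-1-yl acetate]
Product: 6 (2E,6E)-8-hydroxy-3,7-dimethylocta-2,6-dien-1-yl acetate
Conditions: SeO2 (cat.), t-BuOOH, salicylic acid (cat.), CH2Cl2, rt
Reagents that add atoms: tert-butyl hydroperoxide, CC(C)(C)OO (terminal oxidant; the oxygen is passed on by catalytic selenium dioxide, O=[Se]=O)
Why: Riley-type allylic oxidation (ene reaction, then [2,3]-shift) attacks the more electron-rich 6,7-alkene at its (E)-methyl group, the 2,3-alkene being deactivated by the allylic acetate, so the 6E geometry is set.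

Step 4
Reactants: 6 (2E,6E)-8-hydroxygeranyl acetate
Product: 7 (2E,6E)-8-bromo-3,7-dimethylocta-2,6-dien-1-yl acetate
Conditions: CBr4, PPh3, CH2Cl2, −20 to 0 °C
Reagents that add atoms: carbon tetrabromide, BrC(Br)(Br)Br
Why: Appel reaction, in which the alcohol is activated as an alkoxyphosphonium ion and displaced by bromide under neutral conditions that leave the acetate and both E-alkenes untouched.

Step 5
Reactants: 4 β-cyclogeranyl phenyl sulfone; 7 (2E,6E)-8-bromogeranyl acetate
Product: 9 (2E,6E)-3,7-dimethyl-9-(phenylsulfonyl)-9-(2,6,6-trimethylcyclohex-1-en-1-yl)nona-2,6-dien-1-ol, via acetate sulfone 8 (not isolated)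
Conditions: 4, n-BuLi, THF–DMPU, −78 °C; then 7, −78 to −20 °C; then K2CO3, MeOH, rt
Reagents that add atoms: none
Why: The α-sulfonyl carbanion of 4 is alkylated at the primary allylic bromide of 7 (SN2 sulfone-anion allylation, expected to be faster at −78 °C than attack on the acetate), and the acetate of 8 is removed in the same flask by K2CO3-mediated transesterification; the sulfonyl-bearing carbon is formed racemic and is deleted in step 6.

Step 6
Reactants: 9 hydroxy sulfone
Product: 10 (2E,6E)-3,7-dimethyl-9-(2,6,6-trimethylcyclohex-1-en-1-yl)nona-2,6-dien-1-ol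
Conditions: Li, EtNH2, THF, −78 °C; then MeOH
Reagents that add atoms: none
Why: Dissolving-metal reductive desulfonylation, in which electron transfer cleaves the allylic C–S bond and the allyl anion should be protonated at the less substituted exocyclic carbon, keeping the tetrasubstituted ring alkene, while the hydroxyl is shielded as its lithium alkoxide.

Step 7
Reactants: 10 C20 allylic alcohol
Product: 11 (2E,6E)-3,7-dimethyl-9-(2,6,6-trimethylcyclohex-1-en-1-yl)nona-2,6-dienal
Conditions: MnO2, CH2Cl2, rt
Reagents that add atoms: none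
Why: Selective allylic oxidation by MnO2, which leaves the isolated alkenes alone and should not isomerise the 2E double bond.

Step 8
Reactants: 11 C20 enal; 12 4-[(tert-butyldimethylsilyl)oxy]phenol
Product: 15 tert-butyl(dimethyl)silyl ether of the (2S)-chromenol, via benzodioxaborin 13 (not isolated), via ortho-quinone methide 14 (not isolated)
Conditions: PhB(OH)2, EtCO2H (cat.), toluene, 4 Å MS, 80 °C; then 2,2-dimethylpropane-1,3-diol, (R)-3,3'-bis(2,4,6-triisopropylphenyl)-BINOL N-triflylphosphoramide (10 mol %), −78 to −40 °C
Reagents that add atoms: phenylboronic acid, OB(O)c1ccccc1 (its boron and phenyl stand in intermediate 13 only; product 15 holds atoms of 11 and 12 only)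
Why: Proposed new method: in stage one phenylboronic acid esterifies the phenol of 12, binds aldehyde 11 at boron and delivers the ortho carbon to the carbonyl carbon through a six-membered array (boron-templated ortho-hydroxyalkylation, the known first half of the thermal phenol–enal chromenylation), which makes the aryl–C4 bond and stores the adduct as benzodioxaborin 13 below the temperature of its racemic retro-[4+2] fragmentation; in stage two the chiral N-triflylphosphoramide ionises the benzylic C–O bond of 13 at low temperature while the diol takes up the boron, and the O-protonated form of ortho-quinone methide 14 (a 1-(2-hydroxyaryl)allyl cation) is held by the chiral anion through the phenolic O–H as a contact ion pair in which the oxygen closes on the tertiary terminus. The closest known reaction types are the racemic phenylboronic acid-mediated chromenylation (dioxaborin, ortho-quinone methide, oxa-6π electrocyclisation) and the chiral N-triflylphosphoramide-catalysed intramolecular allylic substitution of 2-(3-hydroxyalk-1-enyl)phenols to 2,2-disubstituted 2H-chromenes, which runs through the same kind of ion pair; new are the dioxaborin as cation source in the same pot and the demand that the anion tells methyl from a primary alkyl chain. The pyran ring closes by C–O bond formation at the allyl terminus in a 6-endo-trig sense, the ionic counterpart of the disrotatory oxa-6π closure of the (Z)-s-cis oxatriene. The C2 stereocentre is set by the chiral anion alone, since the delocalised cation has lost the C4 configuration of 13 and the alkene geometry of 11. The step needs carbon–carbon bond formation at the ortho carbon and at the carbonyl carbon of the enal, which the boron template secures, the para position being blocked by the silyloxy group and the two ortho positions of 12 being equivalent. It also needs ring closure to outrun capture of the cation by the 6,7-alkene of the chain, which the intramolecular phenol and the low temperature should secure.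

Step 9
Reactants: 15 silyl ether of the (2S)-chromenol
Product: 16 (2S)-2-methyl-2-[(3E)-4-methyl-6-(2,6,6-trimethylcyclohex-1-en-1-yl)hex-3-en-1-yl]-2H-chromen-6-ol (target)
Conditions: TBAF, AcOH, THF, 0 °C
Reagents that add atoms: none
Why: Fluoride cleaves the aryl silyl ether (desilylation driven by Si–F bond formation) while acetic acid buffers the phenoxide so that the electron-rich chromenol is not oxidised; the stereocentre is not involved.

**Compound list**

1 | β-cyclocitral (2,6,6-trimethylcyclohex-1-ene-1-carbaldehyde) | CC1=C(C=O)C(C)(C)CCC1 | starting material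
2 | β-cyclogeraniol, (2,6,6-trimethylcyclohex-1-en-1-yl)methanol | CC1=C(CO)C(C)(C)CCC1 | intermediate
3 | β-cyclogeranyl bromide, 2-(bromomethyl)-1,3,3-trimethylcyclohex-1-ene | CC1=C(CBr)C(C)(C)CCC1 | intermediate (not isolated)
4 | β-cyclogeranyl phenyl sulfone, {[(2,6,6-trimethylcyclohex-1-en-1-yl)methyl]sulfonyl}benzene | CC1=C(CS(=O)(=O)c2ccccc2)C(C)(C)CCC1 | intermediate
5 | geranyl acetate, (2E)-3,7-dimethylocta-2,6-dien-1-yl acetate | CC(C)=CCC/C(C)=C/COC(C)=O | starting material
6 | (2E,6E)-8-hydroxy-3,7-dimethylocta-2,6-dien-1-yl acetate | OC/C(C)=C/CC/C(C)=C/COC(C)=O | intermediate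
7 | (2E,6E)-8-bromo-3,7-dimethylocta-2,6-dien-1-yl acetate | BrC/C(C)=C/CC/C(C)=C/COC(C)=O | intermediate
8 | (2E,6E)-3,7-dimethyl-9-(phenylsulfonyl)-9-(2,6,6-trimethylcyclohex-1-en-1-yl)nona-2,6-dien-1-yl acetate, racemic at C9 | CC1=C(C(C/C(C)=C/CC/C(C)=C/COC(C)=O)S(=O)(=O)c2ccccc2)C(C)(C)CCC1 | intermediate (not isolated)
9 | (2E,6E)-3,7-dimethyl-9-(phenylsulfonyl)-9-(2,6,6-trimethylcyclohex-1-en-1-yl)nona-2,6-dien-1-ol, racemic at C9 | CC1=C(C(C/C(C)=C/CC/C(C)=C/CO)S(=O)(=O)c2ccccc2)C(C)(C)CCC1 | intermediate
10 | (2E,6E)-3,7-dimethyl-9-(2,6,6-trimethylcyclohex-1-en-1-yl)nona-2,6-dien-1-ol | CC1=C(CC/C(C)=C/CC/C(C)=C/CO)C(C)(C)CCC1 | intermediate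
11 | (2E,6E)-3,7-dimethyl-9-(2,6,6-trimethylcyclohex-1-en-1-yl)nona-2,6-dienal | CC1=C(CC/C(C)=C/CC/C(C)=C/C=O)C(C)(C)CCC1 | intermediate
12 | 4-[(tert-butyldimethylsilyl)oxy]phenol | CC(C)(C)[Si](C)(C)Oc1ccc(O)cc1 | starting material
13 | 6-[(tert-butyldimethylsilyl)oxy]-4-[(1E,5E)-2,6-dimethyl-8-(2,6,6-trimethylcyclohex-1-en-1-yl)octa-1,5-dien-1-yl]-2-phenyl-4H-1,3,2-benzodioxaborinine, racemic at C4 | CC1=C(CC/C(C)=C/CC/C(C)=C/C2OB(c3ccccc3)Oc3ccc(O[Si](C)(C)C(C)(C)C)cc32)C(C)(C)CCC1 | intermediate (not isolated)
14 | 4-[(tert-butyldimethylsilyl)oxy]-6-[(2E,6E)-3,7-dimethyl-9-(2,6,6-trimethylcyclohex-1-en-1-yl)nona-2,6-dien-1-ylidene]cyclohexa-2,4-dien-1-one (ortho-quinone methide; reacts as its O-protonated ion pair with the chiral anion) | CC1=C(CC/C(C)=C/CC/C(C)=C/C=C2C=C(O[Si](C)(C)C(C)(C)C)C=CC2=O)C(C)(C)CCC1 | intermediate (not isolated)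
15 | tert-butyl(dimethyl)({(2S)-2-methyl-2-[(3E)-4-methyl-6-(2,6,6-trimethylcyclohex-1-en-1-yl)hex-3-en-1-yl]-2H-chromen-6-yl}oxy)silane | CC1=C(CC/C(C)=C/CC[C@@]2(C)C=Cc3cc(O[Si](C)(C)C(C)(C)C)ccc3O2)C(C)(C)CCC1 | intermediate
16 | (2S)-2-methyl-2-[(3E)-4-methyl-6-(2,6,6-trimethylcyclohex-1-en-1-yl)hex-3-en-1-yl]-2H-chromen-6-ol | CC1=C(CC/C(C)=C/CC[C@@]2(C)C=Cc3cc(O)ccc3O2)C(C)(C)CCC1 | target

**Step count and risks**

Total steps: 9. Longest linear sequence: 7 steps (1, 2, 5, 6, 7, 8, 9; the branch 3, 4, 5, 6, 7, 8, 9 is equally long).

Steps most likely to fail: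

1. Step 8 (proposed new method). The chiral anion may not discriminate the two faces of the tertiary cation terminus, part of 13 may fragment thermally in stage one and close without control, or the boron by-product may tie up the acid and stop turnover. Fallback with known chemistry, setting out from 11 (with 12) and coming back at 15: the thermal chromenylation (PhB(OH)2, EtCO2H, toluene, 110 °C, Dean–Stark) should give the racemic silyl chromene F1 through 13 and free 14. F1 is then resolved by preparative HPLC on a cellulose tris(3,5-dimethylphenylcarbamate) phase, and the (2S)-enantiomer rejoins the route as 15.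

2. Step 6. Protonation of the allyl anion at the ring carbon would move the double bond out of the ring, and reductive loss of the allylic oxygen is a second possible course. Fallback, setting out from 9 and coming back at 10: silylation (TBSCl, imidazole, DMF) gives the silyl ether of the hydroxy sulfone F2. Palladium-catalysed hydride desulfonylation (PdCl2(dppp), LiBHEt3, THF, 0 °C) then cleaves the C–S bond by oxidative addition to zerovalent palladium, and the π-allyl complex of divalent palladium should take hydride at its less substituted exocyclic terminus to give the silyl ether of the C20 alcohol F3. TBAF returns 10.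

3. Step 5. Alkylation of the hindered α-sulfonyl carbanion may be slow, so that attack on the acetate or elimination of HBr from 7 takes over. Fallback, setting out from 6 and coming back at 10 without any sulfone (step 6 is then not needed): MnO2 oxidises 6 to the 8-oxo acetate F4, and Wittig methylenation (Ph3P=CH2, THF, −78 to 0 °C) gives the triene acetate F5. 9-BBN adds to the terminal vinyl group to give the alkylborane F6, which undergoes B-alkyl Suzuki–Miyaura coupling (PdCl2(dppf), K3PO4, DMF–THF–H2O, 50 °C) with 2,6,6-trimethylcyclohex-1-en-1-yl triflate F7 (from commercial 2,2,6-trimethylcyclohexanone, LiN(i-Pr)2, PhNTf2) to give the acetate of the C20 alcohol F8. K2CO3 in MeOH returns 10.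

Further compounds
F1 | step 8 | racemic tert-butyl(dimethyl)({2-methyl-2-[(3E)-4-methyl-6-(2,6,6-trimethylcyclohex-1-en-1-yl)hex-3-en-1-yl]-2H-chromen-6-yl}oxy)silane | CC1=C(CC/C(C)=C/CCC2(C)C=Cc3cc(O[Si](C)(C)C(C)(C)C)ccc3O2)C(C)(C)CCC1
F2 | step 6 | tert-butyl(dimethyl)silyl ether of hydroxy sulfone 9 | CC1=C(C(C/C(C)=C/CC/C(C)=C/CO[Si](C)(C)C(C)(C)C)S(=O)(=O)c2ccccc2)C(C)(C)CCC1
F3 | step 6 | tert-butyl(dimethyl)silyl ether of alcohol 10 | CC1=C(CC/C(C)=C/CC/C(C)=C/CO[Si](C)(C)C(C)(C)C)C(C)(C)CCC1
F4 | step 5 | (2E,6E)-3,7-dimethyl-8-oxoocta-2,6-dien-1-yl acetate | O=C/C(C)=C/CC/C(C)=C/COC(C)=O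
F5 | step 5 | (2E,6E)-3,7-dimethylnona-2,6,8-trien-1-yl acetate | C=C/C(C)=C/CC/C(C)=C/COC(C)=O
F6 | step 5 | (2E,6E)-9-(9-borabicyclo[3.3.1]nonan-9-yl)-3,7-dimethylnona-2,6-dien-1-yl acetate | CC(=O)OC/C=C(C)/CC/C=C(C)/CCB1C2CCCC1CCC2
F7 | step 5 | 2,6,6-trimethylcyclohex-1-en-1-yl trifluoromethanesulfonate | CC1=C(OS(=O)(=O)C(F)(F)F)C(C)(C)CCC1
F8 | step 5 | (2E,6E)-3,7-dimethyl-9-(2,6,6-trimethylcyclohex-1-en-1-yl)nona-2,6-dien-1-yl acetate | CC1=C(CC/C(C)=C/CC/C(C)=C/COC(C)=O)C(C)(C)CCC1
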